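Readings and results were computed for an exercise; noise was put on by code.

The target in these flasks is counted against the starting material charged, and the runs differ in catalyst loading and in time.

| setting | south | west | ochre | red | teal |
|---|---|---|---|---|---|
| starting material | 22 mM | 22 mM | 22 mM | 22 mM | 22 mM |
| reagent | 1.5 equiv | 1.5 equiv | 1.50 equiv | 1.50 equiv | 1.50 equiv |
| free catalyst | 0.079 mol% | 0.67 mol% | 0.1 mol% | 0.3 mol% | 1 mol% |
| remark | run made earlier | run made earlier |  |  |  |
| time |  |  | 50 min | 50 min | 50 min |

| run | time / min | target / % |
|---|---|---|
| south | 2.00 | 2.7 |
| south | 6.00 | 6.1 |
| south | 12.0 | 11.0 |
| south | 20.0 | 14.4 |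
| south | 25.0 | 17.8 |
| west | 5.00 | 26.5 |
| west | 10.0 | 40.2 |
| west | 15.0 | 49.0 |
| west | 20.0 | 54.7 |
| west | 25.0 | 59.3 |

(each reading ± 0.5 percentage points)

1. amount of target at the end, in percent of the starting material charged for ochre, red, teal, in this order
2. how the row runs (falls, then rises / rises, then falls / falls all the way / hardly changes / rises all the way)

- the numbers in the tables scatter with a standard deviation of 0.5 percentage points
- "hardly changes" means that all values lie within two and a half points (for a concentration: within two and a half percent of the largest)

A bench rule for a catalysed reaction says that a given amount of target costs a given amount of catalyst multiplied by time. Define the loading-time as the fraction of catalyst charged times the minutes run. Teal at its end then holds 0.500 min, red 0.150 min and ochre 0.0500 min.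

The west run supplies the curve against this quantity, with 0.0335 min at its first reading. Doubling the time from 5.00 min to 10.0 min adds 14 percentage points, and doubling again to 20.0 min adds 15 points. The curve can therefore be replaced by its mean gain, 14 points per doubling of loading-time.

The error of that mean can be tested on the south run, which was made at another loading. At 25.0 min, south holds 0.0198 min, and the rule gives 15.8 % against the reading of 17.8 %. The rule thus misses that reading by about 2 points, and at 20.0 min it misses the south reading by 3.2 points, so it is not carried down to the earlier south readings.

Inside the west readings, the rule gives ochre 34.6 % and red 57.0 %. Teal is different, since its loading-time is 2.99 times that of the last west reading, at 25.0 min. The rule there gives 81.5 %, but this is an extrapolation. Teal's figure stands outside the west readings, and on this reckoning the row rises all the way.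

The forecast gives 34 %, 57 % and 80 %, rises all the way, its teal value lying below the reckoning here, with the remark “The last value is an extrapolation.”

The flasks give 34.3 %, 57.2 % and 76.0 %, and the row rises all the way.

    starting material + free catalyst → catalyst intermediate A (k = 45.0 L mol⁻¹ s⁻¹)
    2 free catalyst → spent catalyst (k = 190 L mol⁻¹ s⁻¹)
    catalyst intermediate C → free catalyst + target (k = 0.390 s⁻¹)
    reagent + catalyst intermediate A → catalyst intermediate B (k = 25.0 L mol⁻¹ s⁻¹)
    catalyst intermediate B ⇌ by-product + catalyst intermediate C (K = 0.0160 M, k = 6.40 s⁻¹)

Teal stands 5.5 points below the doubling rule, where ochre stands 0.30 points from it. The main reason for teal's shortfall from full conversion is the loss of 2 free catalyst to spent catalyst: the same run without that step reaches 100 % instead of 76.0 %. Spent catalyst in teal already makes up 95.4 % of the catalyst charged at 50.0 min. Ochre, left for ten times the time, reaches a loading-time of 0.500 min, equal to teal's 0.500 min; after 500 min ochre holds 95.5 % as spent catalyst and, after 500 min, 76.2 % of target.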